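**Retrosynthetic overview**
- The target is 2,4-dimethoxyphenol carrying an unbranched C21 chain at its only free ortho carbon (C6). No ring is built; the benzene ring is bought.
- C21 alkyl ⇐ benzylic carbinol (removal of the benzylic C–O by ionic hydrogenation).
- Carbinol ⇐ 2-hydroxy-3,5-dimethoxybenzaldehyde + eicosyl Grignard (C1 + C20 split at the benzylic carbon).
- Aldehyde ⇐ 2,4-dimethoxyphenol by ortho-selective formylation.

Assumption: the target has no stereocentre, so no enantiocontrol is needed; 2,4-dimethoxyphenol and 1-bromoeicosane are taken as commercial.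

**Route**

Step 1
Reactants: 1 2,4-dimethoxyphenol
Product: 4 2-hydroxy-3,5-dimethoxybenzaldehyde, via aryloxymagnesium chloride 2 (not isolated), via hydroxymethylated aryloxymagnesium chloride 3 (not isolated)
Conditions: MgCl2 (1.5 eq), Et3N (3.75 eq), (CH2O)n (6 eq), MeCN, reflux, 4 h; then 1 M HCl
Reagents that add atoms: paraformaldehyde (formaldehyde), C=O
Why: Magnesium-mediated ortho-formylation (Casnati–Skattebøl): the Mg phenoxide delivers formaldehyde only to the ortho carbon, C6 being the single free one, and a second formaldehyde oxidises the hydroxymethyl intermediate to the aldehyde by Oppenauer-type hydride transfer.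

Step 2
Reactants: 4 2-hydroxy-3,5-dimethoxybenzaldehyde; 5 1-bromoeicosane
Product: 8 rac-1-(2-hydroxy-3,5-dimethoxyphenyl)heneicosan-1-ol, via eicosylmagnesium bromide 6 (not isolated), via bromomagnesium formylphenoxide 7 (not isolated)
Conditions: 5 (2.6 eq), Mg, cat. I2, THF, reflux; then 4, THF, 0 °C → rt; cold 0.5 M HCl
Reagents that add atoms: none
Why: Grignard 1,2-addition: the first equivalent deprotonates the phenol and the second adds to the chelated aldehyde, giving the benzylic stereocentre as a racemate that is erased in step 3.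

Step 3
Reactants: 8 rac-1-(2-hydroxy-3,5-dimethoxyphenyl)heneicosan-1-ol
Product: 9 6-n-heneicosyl-2,4-dimethoxyphenol
Conditions: Et3SiH (3 eq), TFA (10 eq), CH2Cl2, 0 °C → rt, 2 h; aqueous wash
Reagents that add atoms: none
Why: Ionic hydrogenation (silane/acid deoxygenation): TFA ionises the o-hydroxybenzylic alcohol to a benzylic cation of o-quinone-methide type, which takes hydride from the silane, while the aryl ethers, phenol and arene are inert.

**Compound list**
1 | 2,4-dimethoxyphenol | COc1ccc(O)c(OC)c1 | starting material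
2 | chloromagnesium 2,4-dimethoxyphenoxide | COc1ccc(O[Mg]Cl)c(OC)c1 | intermediate
3 | chloromagnesium 2-(hydroxymethyl)-4,6-dimethoxyphenoxide | COc1cc(CO)c(O[Mg]Cl)c(OC)c1 | intermediate
4 | 2-hydroxy-3,5-dimethoxybenzaldehyde | COc1cc(C=O)c(O)c(OC)c1 | intermediate
5 | 1-bromoeicosane | CCCCCCCCCCCCCCCCCCCCBr | starting material
6 | eicosylmagnesium bromide | CCCCCCCCCCCCCCCCCCCC[Mg]Br | intermediate
7 | bromomagnesium 2-formyl-4,6-dimethoxyphenoxide | COc1cc(C=O)c(O[Mg]Br)c(OC)c1 | intermediate
8 | rac-1-(2-hydroxy-3,5-dimethoxyphenyl)heneicosan-1-ol (racemic; stereocentre removed in step 3) | CCCCCCCCCCCCCCCCCCCCC(O)c1cc(OC)cc(OC)c1O | intermediate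
9 | 6-n-heneicosyl-2,4-dimethoxyphenol (achiral) | CCCCCCCCCCCCCCCCCCCCCc1cc(OC)cc(OC)c1O | target

**Total step count:** 3
**Longest linear sequence:** 3 steps (1 → 4 → 8 → 9)

**Steps most likely to fail, with fallbacks**

Step 3 (the benzylic cation may alkylate another electron-rich ring or dimerise instead of being reduced). The fallback sets out from 8 and avoids cation chemistry. Ac2O, pyridine and cat. DMAP in CH2Cl2 give 1-(2-acetoxy-3,5-dimethoxyphenyl)heneicosyl acetate F7. Hydrogenolysis of the benzylic C–OAc bond (H2, 10% Pd/C, EtOAc/AcOH) gives 2-heneicosyl-4,6-dimethoxyphenyl acetate F8. Methanolysis of the aryl acetate (cat. K2CO3, MeOH/THF, rt) comes back to the route at 9.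

Step 2 (sluggish formation of the long-chain Grignard, and reduction or no addition at the deactivated phenoxide aldehyde). The fallback sets out from 4 and 5 and replaces the addition by an olefination. Heating 5 with PPh3 (MeCN, reflux) gives eicosyltriphenylphosphonium bromide F4. NaHMDS in THF at 0 °C, with one extra equivalent for the phenol, converts it to eicosylidenetriphenylphosphorane F5. Wittig reaction with 4 gives (Z)-2-(heneicos-1-en-1-yl)-4,6-dimethoxyphenol F6 as a Z/E mixture, both isomers being usable. Hydrogenation (H2, Pd/C, EtOAc) comes back to the route at 9.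

Step 1 (incomplete conversion or diarylmethane and over-hydroxymethylation products with this very electron-rich phenol). The fallback sets out from 1 and bypasses the aldehyde. O-Allylation (allyl bromide, K2CO3, acetone, reflux) gives 1-(allyloxy)-2,4-dimethoxybenzene F1. Aromatic Claisen rearrangement (N,N-diethylaniline, 190 °C) onto the only free ortho carbon gives 2-allyl-4,6-dimethoxyphenol F2. Cross-metathesis with 1-eicosene (3 eq, Grubbs II 5 mol %, CH2Cl2, 40 °C) gives (E)-2-(heneicos-2-en-1-yl)-4,6-dimethoxyphenol F3 as an E/Z mixture. Hydrogenation (H2, Pd/C, EtOAc) comes back to the route at 9.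

**Further compounds**
F1 | step 1 | 1-(allyloxy)-2,4-dimethoxybenzene | C=CCOc1ccc(OC)cc1OC
F2 | step 1 | 2-allyl-4,6-dimethoxyphenol | C=CCc1cc(OC)cc(OC)c1O
F3 | step 1 | (E)-2-(heneicos-2-en-1-yl)-4,6-dimethoxyphenol | CCCCCCCCCCCCCCCCCC/C=C/Cc1cc(OC)cc(OC)c1O
F4 | step 2 | eicosyltriphenylphosphonium bromide | CCCCCCCCCCCCCCCCCCCC[P+](c1ccccc1)(c1ccccc1)c1ccccc1.[Br-]
F5 | step 2 | eicosylidenetriphenylphosphorane | CCCCCCCCCCCCCCCCCCCC=P(c1ccccc1)(c1ccccc1)c1ccccc1
F6 | step 2 | (Z)-2-(heneicos-1-en-1-yl)-4,6-dimethoxyphenol | C(/CCCCCCCCCCCCCCCCCCC)=C/c1cc(OC)cc(OC)c1O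
F7 | step 3 | 1-(2-acetoxy-3,5-dimethoxyphenyl)heneicosyl acetate | CCCCCCCCCCCCCCCCCCCCC(OC(C)=O)c1cc(OC)cc(OC)c1OC(C)=O
F8 | step 3 | 2-heneicosyl-4,6-dimethoxyphenyl acetate | CCCCCCCCCCCCCCCCCCCCCc1cc(OC)cc(OC)c1OC(C)=O
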